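Take the closed, stirred vessel and follow the steps in it in the order in which each feeds the next: substrate couples to intermediate, second reagent turns intermediate into target, and target exchanges with its isomer.

| flask | substrate | coupling partner | second reagent | remark | time |
|---|---|---|---|---|---|
| ash | 0.0010 M | 0.65 equiv | 0.50 equiv | run made earlier |  |
| maple | 0.0010 M | 0.98 equiv | 0.50 equiv | run made earlier |  |
| elm | 0.0015 M | 1.3 equiv | 0.50 equiv | run made earlier |  |
| flask | 0.0010 M | 1.30 equiv | 0.500 equiv |  | 6.0 min |

| run | time / min | target / % | substrate / % |
|---|---|---|---|
| ash | 0.167 | 7.9 | 42.8 |
| ash | 0.500 | 14.8 | 31.3 |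
| ash | 1.33 | 16.1 | 28.9 |
| ash | 4.00 | 17.0 | 26.6 |
| maple | 0.167 | 8.2 | 25.9 |
| maple | 0.500 | 16.4 | 10.0 |
| maple | 1.33 | 17.1 | 3.6 |
| maple | 4.00 | 17.9 | 3.1 |
| elm | 0.167 | 15.8 | 7.7 |
| elm | 0.500 | 24.0 | 0.5 |
| elm | 1.33 | 19.0 | 1.3 |
| elm | 4.00 | 18.6 | 1.1 |

(standard deviation of a reading: 1 percentage point)

- the numbers in the tables scatter with a standard deviation of 1 percentage point
- reactions considered so far: substrate + coupling partner -> intermediate; second reagent + intermediate -> target; substrate + second reagent -> side product; target <-> isomer of the product

* the best time, 6.0 min at the latest, for target
* the amount of target, in percent of the substrate charged, at that time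
* the first time at which target reaches 10%, in the same percent, in min

Start with the first step. Elm's substrate reading of 7.7% at 0.167 min gives a life of 0.0651 min. Stretch it for this flask's smaller amount of coupling partner, and it becomes about 0.0977 min. So expect the flask's substrate to be nearly spent well before 0.500 min.

Next, second reagent meets intermediate, and maple's target already reads 16.4% at 0.500 min. Target in turn passes to its isomer: elm's target readings fall from 24.0% at 0.500 min to 19.0% at 1.33 min.

Now find the amount that sets the end. From ash to elm, coupling partner rose to twice its equivalents and substrate rose from 0.0010 M to 0.0015 M, yet the last target readings moved from 17.0% to 18.6%, not far beyond the scatter. Second reagent is the limiting reagent, with less charged than coupling partner even in ash. So divide the mean last target reading by the second reagent charged, and call this the target yield per second reagent 0.357. No run varied that charge, so treat the proportion as a commitment. For this flask it gives 17.8% at the end, with a higher peak before 1.33 min, as in elm.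

The forecast gave 20% at 0.55 min and the asked mark at 0.18 min, holding that “The second reagent is limiting”.

The flask gives 20.0% at 0.652 min and reaches the mark at 0.153 min.

    substrate + coupling partner → intermediate (k = 293 L mol⁻¹ s⁻¹)
    second reagent + intermediate → target (k = 52.2 L mol⁻¹ s⁻¹)
    substrate + second reagent → side product (k = 7.72 L mol⁻¹ s⁻¹)
    target ⇌ isomer of the product (K = 1.70, k = 0.0383 s⁻¹)

At 6.00 min it holds 18.0% target, with second reagent at 0% and intermediate still at 50.0%. Put the yield to use once more: for a neighbour flask charged with 0.850 equiv of second reagent, it gives 30.3%, and that neighbour ends with 30.3% target.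

The data stem from a simulated flask on assumed constants, noise included.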